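**Plan** (locants: ring C1 bears CO2H, C2 and C4 the OH groups, C6 the side chain; chain carbons run from C1' (benzylic) to C13' (methyl))

1. Retrosynthesis: the target is the H2/Pd product of a C7'=C8' alkene whose two phenols are benzylated. That alkene is cut by cross-metathesis into two terminal alkenes. In the aryl half, the C1–CO2H bond is cut next (formylation, then oxidation), then C6–C1' (aryl Grignard plus epoxide). In the small half, C10'–C11' is cut (Grignard plus propylene oxide).
2. Forward: the benzene ring is bought. The C1'–C7' chain (plus one sacrificial CH2) is attached at C6, and O-2' is acetylated before any carboxyl carbon is on the ring, so the 3,4-dihydroisocoumarin lactone cannot close. The carboxyl is then put on C1 at the aldehyde level and oxidised, C7' is joined to C8', and one hydrogenation finishes the synthesis.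
3. Stereochemistry: C2' (R) comes from hydrolytic kinetic resolution of a terminal epoxide and C12' (S) from (S)-propylene oxide. Neither centre is touched afterwards.
4. Enabling feature: the unbranched nonamethylene run C3'–C11' between the two acetoxy carbons. C7' and C8' are plain CH2 groups, five and four bonds from the stereocentres and remote from the ring, so a C7'=C8' double bond is a traceless retron whose halves are unhindered terminal alkenes. The only other hydrogen-labile groups are the aryl benzyl ethers, which must be removed anyway, so a single H2/Pd operation saturates the alkene and unmasks both phenols.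

Key step: step 8

Assumption: 1, 3, 10 and 11 (as a THF solution) are taken as commercial, and the (R,R)-(salen)Co catalyst is taken to be the enantiomer that hydrates the (S)-enantiomer of a simple alkyl oxirane.

**Step 1**
Reactants: 1 rac-2-(hex-5-en-1-yl)oxirane (1,2-epoxy-7-octene)
Product: 2 (R)-2-(hex-5-en-1-yl)oxirane
Conditions: (R,R)-(salen)Co(III)OAc (0.5 mol%), H2O (0.55 equiv), neat, 0 °C → rt; distillation
Reagents that add atoms: none
Why: Hydrolytic kinetic resolution, in which the chiral Co(salen) catalyst hydrates the (S)-epoxide much faster, so the unreacted (R)-epoxide that will become C2' should be recovered in high enantiomeric purity and distilled from the diol.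

**Step 2**
Reactants: 3 1,3-bis(benzyloxy)-5-bromobenzene; 2 (R)-2-(hex-5-en-1-yl)oxirane
Product: 5 (2R)-1-[3,5-bis(benzyloxy)phenyl]oct-7-en-2-ol, via arylmagnesium bromide 4 (not isolated)
Conditions: Mg, THF, reflux; then CuI (10 mol%), 2, −30 → 0 °C; aq NH4Cl
Reagents that add atoms: none
Why: Copper-catalysed SN2 opening of a monosubstituted epoxide by an aryl Grignard reagent occurs at the unhindered CH2 terminus, so the C–O stereocentre of 2 is not involved and is carried into 5 as (R).

**Step 3**
Reactants: 5 (2R)-1-[3,5-bis(benzyloxy)phenyl]oct-7-en-2-ol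
Product: 6 (2R)-1-[3,5-bis(benzyloxy)phenyl]oct-7-en-2-yl acetate
Conditions: Ac2O, pyridine, DMAP (cat.), CH2Cl2, 0 °C → rt
Reagents that add atoms: acetic anhydride CC(=O)OC(C)=O
Why: DMAP-catalysed O-acetylation of a secondary alcohol, done before the carboxyl carbon exists so that the δ-lactone (3,4-dihydroisocoumarin) can never form.

**Step 4**
Reactants: 6 (2R)-1-[3,5-bis(benzyloxy)phenyl]oct-7-en-2-yl acetate
Product: 8 2-[(2R)-2-acetoxyoct-7-en-1-yl]-4,6-bis(benzyloxy)benzaldehyde, via benzylidene-dimethyliminium chloride 7 (not isolated)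
Conditions: POCl3, DMF, 0 → 60 °C; then aq NaOAc, rt
Reagents that add atoms: N,N-dimethylformamide CN(C)C=O (formyl carbon); water O (formyl oxygen)
Why: Vilsmeier–Haack formylation of a 1-alkyl-3,5-dialkoxybenzene should occur at one of the two equivalent positions ortho to the chain and para to a benzyloxy group, as is usual for orcinol-type diethers, rather than at the more crowded position between the two ethers, while acetate, benzyl ethers and the isolated alkene are inert.

**Step 5**
Reactants: 8 2-[(2R)-2-acetoxyoct-7-en-1-yl]-4,6-bis(benzyloxy)benzaldehyde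
Product: 9 2-[(2R)-2-acetoxyoct-7-en-1-yl]-4,6-bis(benzyloxy)benzoic acid
Conditions: NaClO2, NaH2PO4, 2-methyl-2-butene (excess), t-BuOH/THF/H2O, 0 °C → rt
Reagents that add atoms: sodium chlorite [Na+].[O-]Cl=O
Why: Pinnick oxidation converts the hindered, non-enolisable aryl aldehyde into the acid under buffered conditions that leave the acetate alone, while 2-methyl-2-butene traps the hypochlorous acid that would otherwise attack the terminal alkene or the electron-rich ring.

**Step 6**
Reactants: 10 (S)-2-methyloxirane; 11 but-3-en-1-ylmagnesium bromide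
Product: 12 (2S)-hept-6-en-2-ol
Conditions: CuI (10 mol%), THF, −40 → 0 °C; aq NH4Cl
Reagents that add atoms: none
Why: Copper-catalysed Grignard opening of propylene oxide at its CH2 carbon forms the C10'–C11' bond and leaves the chiral-pool stereocentre untouched, so C12' is (S).

**Step 7**
Reactants: 12 (2S)-hept-6-en-2-ol
Product: 13 (2S)-hept-6-en-2-yl acetate
Conditions: Ac2O, pyridine, DMAP (cat.), CH2Cl2, 0 °C → rt
Reagents that add atoms: acetic anhydride CC(=O)OC(C)=O
Why: Standard DMAP-catalysed acetylation of a secondary alcohol with retention at the stereocentre.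

**Step 8**
Reactants: 9 2-[(2R)-2-acetoxyoct-7-en-1-yl]-4,6-bis(benzyloxy)benzoic acid; 13 (2S)-hept-6-en-2-yl acetate
Product: 14 2-[(2R,7E,12S)-2,12-diacetoxytridec-7-en-1-yl]-4,6-bis(benzyloxy)benzoic acid (E/Z mixture expected, drawn as E)
Conditions: Grubbs II (5 mol%), 13 (4 equiv), 1,4-benzoquinone (10 mol%), CH2Cl2, 40 °C, Ar sweep
Reagents that add atoms: none
Why: Olefin cross-metathesis by the Chauvin mechanism: the Ru alkylidene adds to one terminal alkene in a [2+2] sense, the ruthenacyclobutane cycloreverts, and repetition with the second partner forms the C7'=C8' bond while ethylene leaves. The closest known reaction type is the Ru-catalysed cross-metathesis of two unhindered terminal (type I) alkenes bearing remote esters or a free carboxylic acid. No ring is closed. No stereocentre is created, and the E/Z ratio of the new alkene is irrelevant because step 9 saturates it. The step needs cross-coupling over homo-coupling and no double-bond migration, which would delete CH2 units from the chain. The first should be secured by the fourfold excess of the cheap partner 13 (its homodimer remains a competent partner) and by both vinyl groups being unhindered and separated from the acetoxy carbons by four and three CH2 groups, the second by 1,4-benzoquinone, which intercepts Ru hydrides.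

**Step 9**
Reactants: 14 2-[(2R,7E,12S)-2,12-diacetoxytridec-7-en-1-yl]-4,6-bis(benzyloxy)benzoic acid
Product: 15 2-[(2R,12S)-2,12-diacetoxytridecyl]-4,6-dihydroxybenzoic acid
Conditions: H2 (1 atm), 10% Pd/C, EtOAc, rt
Reagents that add atoms: none
Why: Heterogeneous catalytic hydrogenation should saturate the C7'=C8' alkene (both geometric isomers converge) and hydrogenolyse the two aryl benzyl ethers under neutral conditions that leave the secondary alkyl acetates, the free acid and both stereocentres untouched.

**Compound list**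
1 | rac-2-(hex-5-en-1-yl)oxirane (1,2-epoxy-7-octene) | C=CCCCCC1CO1 | starting material
2 | (R)-2-(hex-5-en-1-yl)oxirane | C=CCCCC[C@@H]1CO1 | intermediate
3 | 1,3-bis(benzyloxy)-5-bromobenzene | Brc1cc(OCc2ccccc2)cc(OCc2ccccc2)c1 | starting material
4 | [3,5-bis(benzyloxy)phenyl]magnesium bromide | Br[Mg]c1cc(OCc2ccccc2)cc(OCc2ccccc2)c1 | intermediate (not isolated)
5 | (2R)-1-[3,5-bis(benzyloxy)phenyl]oct-7-en-2-ol | C=CCCCC[C@@H](O)Cc1cc(OCc2ccccc2)cc(OCc2ccccc2)c1 | intermediate
6 | (2R)-1-[3,5-bis(benzyloxy)phenyl]oct-7-en-2-yl acetate | C=CCCCC[C@@H](OC(C)=O)Cc1cc(OCc2ccccc2)cc(OCc2ccccc2)c1 | intermediate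
7 | {2-[(2R)-2-acetoxyoct-7-en-1-yl]-4,6-bis(benzyloxy)benzylidene}dimethyliminium chloride | C=CCCCC[C@@H](OC(C)=O)Cc1cc(OCc2ccccc2)cc(OCc2ccccc2)c1C=[N+](C)C.[Cl-] | intermediate (not isolated)
8 | 2-[(2R)-2-acetoxyoct-7-en-1-yl]-4,6-bis(benzyloxy)benzaldehyde | C=CCCCC[C@@H](OC(C)=O)Cc1cc(OCc2ccccc2)cc(OCc2ccccc2)c1C=O | intermediate
9 | 2-[(2R)-2-acetoxyoct-7-en-1-yl]-4,6-bis(benzyloxy)benzoic acid | C=CCCCC[C@@H](OC(C)=O)Cc1cc(OCc2ccccc2)cc(OCc2ccccc2)c1C(=O)O | intermediate
10 | (S)-2-methyloxirane ((S)-propylene oxide) | C[C@H]1CO1 | starting material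
11 | but-3-en-1-ylmagnesium bromide | C=CCC[Mg]Br | starting material
12 | (2S)-hept-6-en-2-ol | C=CCCC[C@H](C)O | intermediate
13 | (2S)-hept-6-en-2-yl acetate | C=CCCC[C@H](C)OC(C)=O | intermediate
14 | 2-[(2R,7E,12S)-2,12-diacetoxytridec-7-en-1-yl]-4,6-bis(benzyloxy)benzoic acid | CC(=O)O[C@H](CCCC/C=C/CCC[C@H](C)OC(C)=O)Cc1cc(OCc2ccccc2)cc(OCc2ccccc2)c1C(=O)O | intermediate
15 | 2-[(2R,12S)-2,12-diacetoxytridecyl]-4,6-dihydroxybenzoic acid | CC(=O)O[C@H](CCCCCCCCC[C@H](C)OC(C)=O)Cc1cc(O)cc(O)c1C(=O)O | target

**Step count**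
Total: 9 steps. Longest linear sequence: 7 steps (1, 2, 3, 4, 5, 8, 9).

**Steps most likely to fail, with fallbacks**

Step 8 (cross-metathesis). What may go wrong is statistical partition into the two homodimers, ruthenium-hydride-induced double-bond migration that shortens the chain by CH2 units, or slowing of the catalyst by the free acid. The fallback forms the same C7'–C8' bond at the sp3 level by an alkyl–alkyl Suzuki–Miyaura coupling and sets out from 9. BnBr/K2CO3 in DMF should give benzyl 2-[(2R)-2-acetoxyoct-7-en-1-yl]-4,6-bis(benzyloxy)benzoate F1. Lemieux–Johnson cleavage (cat. OsO4, NaIO4, 2,6-lutidine, dioxane/H2O) removes the terminal CH2 to give benzyl 2-[(2R)-2-acetoxy-7-oxoheptyl]-4,6-bis(benzyloxy)benzoate F2. NaBH4 (MeOH/THF, 0 °C) reduces it to benzyl 2-[(2R)-2-acetoxy-7-hydroxyheptyl]-4,6-bis(benzyloxy)benzoate F3, and CBr4/PPh3 converts this into benzyl 2-[(2R)-2-acetoxy-7-bromoheptyl]-4,6-bis(benzyloxy)benzoate F4. In parallel, 10 is opened with allylmagnesium bromide (CuI cat.) to (2S)-hex-5-en-2-ol F5, acetylated to (2S)-hex-5-en-2-yl acetate F6 and hydroborated with 9-BBN-H to (2S)-6-(9-borabicyclo[3.3.1]nonan-9-yl)hexan-2-yl acetate F7. Pd(OAc)2/PCy3, K3PO4·H2O, THF, rt should couple F4 with F7 to benzyl 2-[(2R,12S)-2,12-diacetoxytridecyl]-4,6-bis(benzyloxy)benzoate F8. Hydrogenolysis (H2, Pd/C) removes the three benzyl groups and comes back to the route at 15.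

Step 4 (formylation). What may go wrong is slow attack of the bulky chloroiminium electrophile next to the branched side chain, attack at the position between the two benzyloxy groups or double formylation, and acid-promoted loss of a benzyl group on heating. The fallback sets out from 6. NBS (1.0 equiv, MeCN, 0 °C, dark), a smaller electrophile, should brominate the ring ortho to the chain and para to a benzyloxy group to give (2R)-1-[3,5-bis(benzyloxy)-2-bromophenyl]oct-7-en-2-yl acetate F9. Pd-catalysed hydroxycarbonylation (Pd(OAc)2, Xantphos, CO 1 atm, H2O, Et3N, dioxane, 80 °C) then turns the C–Br bond directly into the carboxylic acid and comes back to the route at 9, bypassing 7, 8 and step 5.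

Step 2 (epoxide opening). What may go wrong is sluggish aryl transfer from copper to the long-chain epoxide, so that opening by bromide (bromohydrin formation) and biaryl coupling consume the resolved epoxide. The fallback changes the order of bond construction and takes C2' from the chiral pool; it sets out from 3, converted into 4 as before. CuI-catalysed opening of the far more reactive (S)-epichlorohydrin should give (2S)-1-[3,5-bis(benzyloxy)phenyl]-3-chloropropan-2-ol F10. NaOH closes it to (2S)-2-[3,5-bis(benzyloxy)benzyl]oxirane F11. Pent-4-en-1-ylmagnesium bromide F12 (from 5-bromopent-1-ene and Mg) with CuI (cat.) opens F11 at its CH2 terminus, forming C3'–C4', and comes back to the route at 5. Step 1 is then not needed.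

**Further compounds**
F1 | step 8 | benzyl 2-[(2R)-2-acetoxyoct-7-en-1-yl]-4,6-bis(benzyloxy)benzoate | C=CCCCC[C@@H](OC(C)=O)Cc1cc(OCc2ccccc2)cc(OCc2ccccc2)c1C(=O)OCc1ccccc1
F2 | step 8 | benzyl 2-[(2R)-2-acetoxy-7-oxoheptyl]-4,6-bis(benzyloxy)benzoate | O=CCCCC[C@@H](OC(C)=O)Cc1cc(OCc2ccccc2)cc(OCc2ccccc2)c1C(=O)OCc1ccccc1
F3 | step 8 | benzyl 2-[(2R)-2-acetoxy-7-hydroxyheptyl]-4,6-bis(benzyloxy)benzoate | OCCCCC[C@@H](OC(C)=O)Cc1cc(OCc2ccccc2)cc(OCc2ccccc2)c1C(=O)OCc1ccccc1
F4 | step 8 | benzyl 2-[(2R)-2-acetoxy-7-bromoheptyl]-4,6-bis(benzyloxy)benzoate | BrCCCCC[C@@H](OC(C)=O)Cc1cc(OCc2ccccc2)cc(OCc2ccccc2)c1C(=O)OCc1ccccc1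
F5 | step 8 | (2S)-hex-5-en-2-ol | C=CCC[C@H](C)O
F6 | step 8 | (2S)-hex-5-en-2-yl acetate | C=CCC[C@H](C)OC(C)=O
F7 | step 8 | (2S)-6-(9-borabicyclo[3.3.1]nonan-9-yl)hexan-2-yl acetate | CC(=O)O[C@@H](C)CCCCB1C2CCCC1CCC2
F8 | step 8 | benzyl 2-[(2R,12S)-2,12-diacetoxytridecyl]-4,6-bis(benzyloxy)benzoate | CC(=O)O[C@H](CCCCCCCCC[C@H](C)OC(C)=O)Cc1cc(OCc2ccccc2)cc(OCc2ccccc2)c1C(=O)OCc1ccccc1
F9 | step 4 | (2R)-1-[3,5-bis(benzyloxy)-2-bromophenyl]oct-7-en-2-yl acetate | C=CCCCC[C@@H](OC(C)=O)Cc1cc(OCc2ccccc2)cc(OCc2ccccc2)c1Br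
F10 | step 2 | (2S)-1-[3,5-bis(benzyloxy)phenyl]-3-chloropropan-2-ol | ClC[C@@H](O)Cc1cc(OCc2ccccc2)cc(OCc2ccccc2)c1
F11 | step 2 | (2S)-2-[3,5-bis(benzyloxy)benzyl]oxirane | C1[C@@H](O1)Cc2cc(OCc3ccccc3)cc(OCc3ccccc3)c2
F12 | step 2 | pent-4-en-1-ylmagnesium bromide | C=CCCC[Mg]Br
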